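The earlier runs and the new flask are calculated from invented constants, and the scatter is random.

What matched between the two earlier runs was not a percentage but a percentage multiplied by the charge. In the spring run 27.6% of the charge was no longer solid; this is the lost share, and my rule was that, at this one temperature and while solid remains, the lost share times the charge stays the same. The dawn run lost 17.7% of its larger charge, which on the spring charge is 27.9%, and the two differ by less than the scatter of 0.5 percentage points.

| flask | solid substrate | remark | time |
|---|---|---|---|
| spring | 0.42 M | run made earlier |  |
| dawn | 0.66 M | run made earlier |  |
| flask | 0.30 M |  | 5.0 h |

| run | time / h | target / % | isomer of the product / % | solid substrate / % |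
|---|---|---|---|---|
| spring | 0.500 | 2.8 | 22.2 | 72.0 |
| spring | 1.33 | 2.2 | 21.6 | 73.2 |
| spring | 2.50 | 2.0 | 22.3 | 72.3 |
| spring | 4.00 | 2.2 | 22.2 | 71.9 |
| dawn | 0.333 | 1.6 | 13.5 | 82.6 |
| dawn | 0.667 | 1.7 | 14.6 | 81.3 |
| dawn | 1.50 | 1.2 | 13.8 | 82.3 |
| dawn | 4.00 | 1.2 | 13.1 | 82.9 |

(scatter of a reading: 0.5 percentage points)

- given per volume of solution although it is solid: solid substrate
- on the list of suspects stand: isomer of the product <-> starting material; target <-> isomer of the product; starting material <-> target; solid substrate <-> starting material
- at the start none of the solid substrate is in solution
- what has only dissolved of solid substrate counts as not reacted

1. how much target there is at 5.0 h, in percent of the solid substrate charged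
2. how much isomer of the product there is at 5.0 h, in percent of the solid substrate charged
3. amount of target if the flask were left three thousand times as long, in percent of the solid substrate charged

I ran the flask slowly in my head. In the first instants it held solid and nothing in solution, and material then began to leave the solid. The readings did not show this middle stage: the first dawn reading, at 19.98 min, already stood at 13.5% isomer. After that the spring solid moved 0.1 points between its first and last readings, less than the scatter. I read this as thermodynamic control. The balance at the last spring reading fell 3.70% short, a small correction that I took to be dissolved starting material.

What was about to matter was whether solid would survive. The flask's charge is smaller than the spring charge by a factor of 1.40, so I reckoned the flask's lost share at 38.7%, below the whole charge. Scaling the spring means by the same factor, I reckoned 3.22% target and 30.9% isomer. The forecast gave 3.1% target, 30% isomer and 3.1% for the long wait: “Waiting longer therefore changes nothing.”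

    isomer of the product ⇌ starting material (k = 0.00700 /s)
    target ⇌ isomer of the product (K = 11.0, k = 0.00730 /s)
    starting material ⇌ target (K = 0.600, k = 0.0160 /s)
    solid substrate ⇌ starting material, rate k4*(cs4 - [starting material]) while solid is left; crystals form when [starting material] > cs4 (solubility = 14.0 mM, k = 0.110 /s)

The flask gave 2.80% target and 30.8% isomer, and 2.80% target after the long wait, so the forecast held. Its solid stood at 61.7% at 0.500 h and still at 61.7% at 50.0 h, against the 61.3% left by the lost share. A neighbouring flask charged with 0.12 M kept less solid: the lost share, scaled to that charge, reckons at 96.8%, leaving 3.23% as solid, and that flask held 4.33% solid at 5.00 h.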